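**Plan**

- Retrosynthesis: cut (a) the sulfonate S–O bond that masks the 4-hydroxyphenyl oxygen; (b) the C8–CH2 bond of the prenyl group, traced by a retro-aromatic Claisen shift to an O7–C(CH3)2CH=CH2 ether; (c) the C3=C4 bond of the pyran ring, leaving a vinyl group on C4a and an identical ether on O1; (d) both O–C(CH3)2 bonds, the vinyl C=C, the aryl–CHO bond and the aryl–C(=O) bond.
- Forward: phloroglucinol is acylated (Hoesch) and formylated (Vilsmeier–Haack), the two outer hydroxyls are etherified in one operation, the aldehyde is methylenated, the pyran ring is closed, the remaining ether migrates to carbon, and the sulfonate is removed. The pyran ring is the only ring made.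
- Enabling feature: O1 and C4 of the pyran ring sit on adjacent carbons (C8a, C4a) of the phloroglucinol ring and C2 is a quaternary gem-dimethyl carbon. An ortho pair Ar–CH=CH2 / Ar–O–C(CH3)2–CH=CH2 therefore holds two terminal alkenes ready for a six-membered metathesis closure that gives C3=C4 directly at the chromene oxidation level. The same tertiary allyl ether on the neighbouring O7 is a latent C8 prenyl group, so one C5 reagent supplies both isoprenoid units and the position of the ether decides which oxygen enters the ring.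
- Stereochemistry: the target has no stereocentre; the cis C3=C4 alkene is fixed by the ring.

Key step: step 6

Remark: locants in 7 to 9 refer to the benzoyl ring (C1 carries the ketone); locants in 10 to 13 are those of 2H-chromene.

**Route**

Step 1
Reactants: 1 4-hydroxybenzonitrile
Product: 2 4-cyanophenyl 4-methylbenzenesulfonate
Conditions: TsCl, Et3N, DMAP (cat.), CH2Cl2, 0 °C to rt
Reagents that add atoms: p-toluenesulfonyl chloride, Cc1ccc(S(=O)(=O)Cl)cc1
Why: O-sulfonylation of the phenol masks the one oxygen that must stay free of allyl groups later, as an aryl sulfonate that should tolerate HCl/ZnCl2, POCl3, zerovalent palladium, heat and ruthenium carbenes and is removed by hydroxide.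

Step 2
Reactants: 2 4-cyanophenyl 4-methylbenzenesulfonate; 3 phloroglucinol (benzene-1,3,5-triol)
Product: 5 4-(2,4,6-trihydroxybenzoyl)phenyl 4-methylbenzenesulfonate, via ketiminium chloride 4 (not isolated)
Conditions: ZnCl2, HCl (g), Et2O, 0 °C to rt; then H2O, 100 °C
Reagents that add atoms: water, O
Why: Houben–Hoesch acylation, in which the nitrile activated by HCl/ZnCl2 is attacked by one of the three equivalent nucleophilic carbons of phloroglucinol, the ketiminium salt deactivates the ring against a second acylation, and hydrolysis gives the diaryl ketone with its oxygen from water.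

Step 3
Reactants: 5 4-(2,4,6-trihydroxybenzoyl)phenyl 4-methylbenzenesulfonate
Product: 7 4-(3-formyl-2,4,6-trihydroxybenzoyl)phenyl 4-methylbenzenesulfonate, via aryl iminium chloride 6 (not isolated)
Conditions: POCl3, DMF, EtOAc, 0 °C to rt; then H2O, 60 °C
Reagents that add atoms: N,N-dimethylformamide, CN(C)C=O (formyl carbon); water, O (formyl oxygen)
Why: Vilsmeier–Haack formylation, in which the chloroiminium ion attacks one of the two equivalent free ring carbons of the acylphloroglucinol, the iminium group prevents a second formylation, and hydrolysis gives the salicylaldehyde.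

Step 4
Reactants: 7 4-(3-formyl-2,4,6-trihydroxybenzoyl)phenyl 4-methylbenzenesulfonate
Product: 8 4-{3-formyl-2-hydroxy-4,6-bis[(2-methylbut-3-en-2-yl)oxy]benzoyl}phenyl 4-methylbenzenesulfonate
Conditions: tert-butyl 2-methylbut-3-en-2-yl carbonate (2.5 equiv), Pd(PPh3)4 (5 mol %), THF, 0 °C
Reagents that add atoms: tert-butyl 2-methylbut-3-en-2-yl carbonate, C=CC(C)(C)OC(=O)OC(C)(C)C
Why: Tsuji–Trost-type O-allylation, in which zerovalent palladium ionizes the tertiary carbonate to a 1,1-dimethylallyl palladium cation and tert-butoxide (after loss of CO2), the phenoxide attacks the more substituted allyl terminus under kinetic control at 0 °C, and the C4–OH and C6–OH (each next to the ring C5–H) should react in preference to the C2–OH, which is wedged between the two carbonyl-bearing carbons and strongly hydrogen-bonded.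

Step 5
Reactants: 8 4-{3-formyl-2-hydroxy-4,6-bis[(2-methylbut-3-en-2-yl)oxy]benzoyl}phenyl 4-methylbenzenesulfonate
Product: 9 4-{3-ethenyl-2-hydroxy-4,6-bis[(2-methylbut-3-en-2-yl)oxy]benzoyl}phenyl 4-methylbenzenesulfonate
Conditions: MePPh3Br (2.5 equiv), KOtBu (2.4 equiv), THF, 0 °C to rt
Reagents that add atoms: methyltriphenylphosphonium bromide, C[P+](c1ccccc1)(c1ccccc1)c1ccccc1.[Br-] (CH2 delivered as its ylide)
Why: Wittig methylenation of the aldehyde, with one equivalent of ylide consumed by the single chelated phenol, while the diaryl ketone is shielded by two ortho substituents and should not react.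

Step 6
Reactants: 9 4-{3-ethenyl-2-hydroxy-4,6-bis[(2-methylbut-3-en-2-yl)oxy]benzoyl}phenyl 4-methylbenzenesulfonate
Product: 10 4-{5-hydroxy-2,2-dimethyl-7-[(2-methylbut-3-en-2-yl)oxy]-2H-chromene-6-carbonyl}phenyl 4-methylbenzenesulfonate
Conditions: second-generation Grubbs catalyst (5 mol %), CH2Cl2 (0.01 M), 40 °C
Reagents that add atoms: none
Why: Ring-closing olefin metathesis: the ruthenium carbene loads onto the unhindered styrene CH=CH2, adds across the terminal alkene of the ortho O–C(CH3)2–CH=CH2 group through a ruthenacyclobutane, and cycloreversion forms the C3=C4 bond and releases ethene. The closest known reaction type is the ring-closing metathesis of 2-(allyloxy)styrenes to 2H-chromenes, including 2,2-disubstituted ones. The pyran ring is closed as a six-membered ring with the new double bond inside it, by joining two terminal sp2 carbons held together by the aryl C4a–C8a–O1–C2 unit, with the gem-dimethyl group favouring the folded conformer. No stereocentre is formed and the cis geometry of the new alkene is imposed by the ring. The step needs closure onto the C4 ether oxygen only, which the substrate secures because that is the only ether ortho to the vinyl group: the C6 ether is para to it and cannot reach, the C2 oxygen carries no alkene, and the gem-dimethyl groups make both ether alkenes poor partners for intermolecular metathesis at high dilution. It also needs both tertiary allyl ethers to stay on oxygen, which 40 °C should secure because their [3,3] shift to the free C5 position sets in only at higher temperature.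

Step 7
Reactants: 10 4-{5-hydroxy-2,2-dimethyl-7-[(2-methylbut-3-en-2-yl)oxy]-2H-chromene-6-carbonyl}phenyl 4-methylbenzenesulfonate
Product: 12 4-[5,7-dihydroxy-2,2-dimethyl-8-(3-methylbut-2-en-1-yl)-2H-chromene-6-carbonyl]phenyl 4-methylbenzenesulfonate, via ortho-dienone 11 (not isolated)
Conditions: PhMe (degassed), 110 °C
Reagents that add atoms: none
Why: Aromatic Claisen rearrangement, a [3,3] shift that delivers the terminal CH2 of the 1,1-dimethylallyl ether to C8, the only free ortho carbon (the other carries the aroyl group), so the allyl unit arrives inverted as the linear prenyl group and the dienone tautomerizes to the 7-phenol.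

Step 8
Reactants: 12 4-[5,7-dihydroxy-2,2-dimethyl-8-(3-methylbut-2-en-1-yl)-2H-chromene-6-carbonyl]phenyl 4-methylbenzenesulfonate
Product: 13 vismiaphenone E, [5,7-dihydroxy-2,2-dimethyl-8-(3-methylbut-2-en-1-yl)-2H-chromen-6-yl](4-hydroxyphenyl)methanone
Conditions: KOH, 1,4-dioxane/H2O, 80 °C, under argon; then 1 M HCl to pH 4
Reagents that add atoms: none
Why: Base hydrolysis of the aryl sulfonate by attack of hydroxide at sulfur (S–O cleavage) releases the phenoxide para to the ketone; hydroxide in aqueous dioxane is used so that no methyl tosylate can form, and the chromene, the prenyl group and the phenoxides should be stable to base.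

**Compound list**

1 | 4-hydroxybenzonitrile | N#Cc1ccc(O)cc1 | starting material
2 | 4-cyanophenyl 4-methylbenzenesulfonate | N#Cc1ccc(OS(=O)(=O)c2ccc(C)cc2)cc1 | intermediate
3 | phloroglucinol (benzene-1,3,5-triol) | Oc1cc(O)cc(O)c1 | starting material
4 | ketiminium chloride of 5 (not isolated) | [NH2+]=C(c1ccc(OS(=O)(=O)c2ccc(C)cc2)cc1)c1c(O)cc(O)cc1O.[Cl-] | intermediate
5 | 4-(2,4,6-trihydroxybenzoyl)phenyl 4-methylbenzenesulfonate | Cc1ccc(S(=O)(=O)Oc2ccc(C(=O)c3c(O)cc(O)cc3O)cc2)cc1 | intermediate
6 | aryl N,N-dimethyliminium chloride of 7 (not isolated) | C[N+](C)=Cc1c(O)cc(O)c(C(=O)c2ccc(OS(=O)(=O)c3ccc(C)cc3)cc2)c1O.[Cl-] | intermediate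
7 | 4-(3-formyl-2,4,6-trihydroxybenzoyl)phenyl 4-methylbenzenesulfonate | O=Cc1c(O)cc(O)c(C(=O)c2ccc(OS(=O)(=O)c3ccc(C)cc3)cc2)c1O | intermediate
8 | 4-{3-formyl-2-hydroxy-4,6-bis[(2-methylbut-3-en-2-yl)oxy]benzoyl}phenyl 4-methylbenzenesulfonate | O=Cc1c(OC(C)(C)C=C)cc(OC(C)(C)C=C)c(C(=O)c2ccc(OS(=O)(=O)c3ccc(C)cc3)cc2)c1O | intermediate
9 | 4-{3-ethenyl-2-hydroxy-4,6-bis[(2-methylbut-3-en-2-yl)oxy]benzoyl}phenyl 4-methylbenzenesulfonate | C=Cc1c(OC(C)(C)C=C)cc(OC(C)(C)C=C)c(C(=O)c2ccc(OS(=O)(=O)c3ccc(C)cc3)cc2)c1O | intermediate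
10 | 4-{5-hydroxy-2,2-dimethyl-7-[(2-methylbut-3-en-2-yl)oxy]-2H-chromene-6-carbonyl}phenyl 4-methylbenzenesulfonate | CC1(C)C=Cc2c(O1)cc(OC(C)(C)C=C)c(C(=O)c3ccc(OS(=O)(=O)c4ccc(C)cc4)cc3)c2O | intermediate
11 | ortho-dienone from the [3,3] shift of 10, racemic at C8 (not isolated) | CC(C)=CCC1C(=O)C(C(=O)c3ccc(OS(=O)(=O)c4ccc(C)cc4)cc3)=C(O)C2=C1OC(C)(C)C=C2 | intermediate
12 | 4-[5,7-dihydroxy-2,2-dimethyl-8-(3-methylbut-2-en-1-yl)-2H-chromene-6-carbonyl]phenyl 4-methylbenzenesulfonate | CC(C)=CCc1c(O)c(C(=O)c2ccc(OS(=O)(=O)c3ccc(C)cc3)cc2)c(O)c2c1OC(C)(C)C=C2 | intermediate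
13 | vismiaphenone E | CC(C)=CCc1c(O)c(C(=O)c2ccc(O)cc2)c(O)c2c1OC(C)(C)C=C2 | target

**Totals**

Total step count: 8. Longest linear sequence: 8 steps (1 → 2 → 5 → 7 → 8 → 9 → 10 → 12 → 13); phloroglucinol 3 enters at step 2.

**Steps most likely to fail**

1. Step 4. The diacylphenoxide is a good leaving group, so zerovalent palladium may re-ionize the first-formed tertiary ethers and scramble them to linear O-prenyl or C-allylated material, and the second, chelated hydroxyl may be etherified incompletely. Fallback, from 7 back to 8: irreversible copper-catalysed O-alkylation with 3-chloro-3-methylbut-1-yne (CuCl2·2H2O cat., DBU, MeCN, 0 °C) should give the bis(propargyl) ether 4-{3-formyl-2-hydroxy-4,6-bis[(2-methylbut-3-yn-2-yl)oxy]benzoyl}phenyl 4-methylbenzenesulfonate F1. Semi-hydrogenation of both alkynes (H2, Pd/CaCO3 poisoned with Pb(OAc)2 (Lindlar catalyst), quinoline, EtOAc, rt) then returns to 8.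

2. Step 6. Turnover may be slow because the ether alkene is neopentyl-like and the intermediate 2-alkoxybenzylidene can rest as a chelate, and raising the temperature to compensate invites a premature [3,3] shift of the C4 ether to C5. Fallback, from 5 back to 10, building the chromene by pericyclic chemistry instead:
   - CuCl2-catalysed O-alkylation of the non-chelated 4-OH of 5 with 3-chloro-3-methylbut-1-yne (DBU, MeCN, 0 °C) should give 4-{2,6-dihydroxy-4-[(2-methylbut-3-yn-2-yl)oxy]benzoyl}phenyl 4-methylbenzenesulfonate F2.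
   - Heating (xylene, 140 °C) should trigger propargyl Claisen rearrangement, 1,5-hydrogen shift and oxa-6π electrocyclization onto one of the two equivalent ortho carbons, giving 4-(5,7-dihydroxy-2,2-dimethyl-2H-chromene-6-carbonyl)phenyl 4-methylbenzenesulfonate F3.
   - O-alkylation of the less hindered 7-OH with tert-butyl 2-methylbut-3-en-2-yl carbonate and Pd(PPh3)4 (THF, 0 °C) rejoins the route at 10.

3. Step 5. The ylide or alkoxide may attack sulfur of the activated aryl sulfonate, and addition to the phenoxide-deactivated, hindered aldehyde may be sluggish. Fallback, from 8 back to 9, by Peterson olefination: addition of (trimethylsilyl)methylmagnesium chloride (2.5 equiv, THF, −78 °C) to the aldehyde should give racemic 4-{2-hydroxy-3-[1-hydroxy-2-(trimethylsilyl)ethyl]-4,6-bis[(2-methylbut-3-en-2-yl)oxy]benzoyl}phenyl 4-methylbenzenesulfonate F4. Base-promoted syn-elimination (KH, THF, 0 °C to rt) then returns to 9.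

**Further compounds**

F1 | step 4 | 4-{3-formyl-2-hydroxy-4,6-bis[(2-methylbut-3-yn-2-yl)oxy]benzoyl}phenyl 4-methylbenzenesulfonate | O=Cc1c(OC(C)(C)C#C)cc(OC(C)(C)C#C)c(C(=O)c2ccc(OS(=O)(=O)c3ccc(C)cc3)cc2)c1O
F2 | step 6 | 4-{2,6-dihydroxy-4-[(2-methylbut-3-yn-2-yl)oxy]benzoyl}phenyl 4-methylbenzenesulfonate | C#CC(C)(C)Oc1cc(O)c(C(=O)c2ccc(OS(=O)(=O)c3ccc(C)cc3)cc2)c(O)c1
F3 | step 6 | 4-(5,7-dihydroxy-2,2-dimethyl-2H-chromene-6-carbonyl)phenyl 4-methylbenzenesulfonate | CC1(C)C=Cc2c(O1)cc(O)c(C(=O)c3ccc(OS(=O)(=O)c4ccc(C)cc4)cc3)c2O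
F4 | step 5 | 4-{2-hydroxy-3-[1-hydroxy-2-(trimethylsilyl)ethyl]-4,6-bis[(2-methylbut-3-en-2-yl)oxy]benzoyl}phenyl 4-methylbenzenesulfonate (racemic) | C[Si](C)(C)CC(O)c1c(OC(C)(C)C=C)cc(OC(C)(C)C=C)c(C(=O)c2ccc(OS(=O)(=O)c3ccc(C)cc3)cc2)c1O
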